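**Retrosynthetic overview**
- Target 17 ⇐ trans-selective hydride reduction of dihydroisoquinoline 16 (C1 set from C3) ⇐ Bischler–Napieralski closure of biaryl acetamide 15; the nitrogen ring is formed last.
- Biaryl bond C5–C1' ⇐ polarity-reversed coupling: naphthol 6 is oxidised by a trivalent iodine reagent to a naphthoxenium (vinylogous enolonium) equivalent, which is attacked at C4 by the electron-rich ring of acetamide 12. Two normally nucleophilic arene carbons are joined without halide or boron handles.
- Naphthol 6 ⇐ anionic annulation of an ortho-methallyl benzamide; the naphthalene ring is formed first.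
- Acetamide 12 ⇐ aryl Grignard opening of (S)-N-Boc-2-methylaziridine; C3 comes from the chiral pool.
- Ring order: naphthalene ring, then biaryl axis, then nitrogen ring.

Assumption: the SMILES defines C1 (S) and C3 (S) but not the hindered biaryl axis, so the route controls the two carbon stereocentres and gives the axis as a pair of atropo-diastereomers (both match the given structure), separated by chromatography at the end if one is wanted.

**Step 1**
Reactants: 1 N,N-diethyl-2-methoxybenzamide; 2 3-bromo-2-methylprop-1-ene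
Product: 5 N,N-diethyl-2-methoxy-6-(2-methylprop-2-en-1-yl)benzamide, via aryllithium 3 (not isolated), via arylmagnesium bromide 4 (not isolated)
Conditions: s-BuLi, TMEDA, THF, −78 °C; MgBr2·OEt2, −78 °C → 0 °C; 2, 0 °C → rt
Reagents that add atoms: none
Why: Directed ortho-metalation: the tertiary amide is a stronger director than OMe, so lithiation occurs only at C6, and transmetalation to magnesium gives an aryl nucleophile that is allylated cleanly by the symmetrical methallyl bromide; no stereocentre.

**Step 2**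
Reactants: 5 N,N-diethyl-2-methoxy-6-(2-methylprop-2-en-1-yl)benzamide
Product: 6 8-methoxy-3-methylnaphthalen-1-ol
Conditions: LiN(i-Pr)2 (2.2 equiv), THF, −78 °C → rt; then aq. HCl
Reagents that add atoms: none
Why: Anionic benzannulation of an ortho-allyl benzamide: the base removes the benzylic/allylic proton, the far end of the delocalised carbanion acylates itself on the neighbouring amide with loss of diethylamide, and enolisation gives the naphthol with methyl at C3 and OMe at C8 fixed by the substrate; no stereocentre.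

**Step 3**
Reactants: 7 1-bromo-3,5-dimethoxybenzene; 8 tert-butyl (2S)-2-methylaziridine-1-carboxylate
Product: 10 tert-butyl N-[(2S)-1-(3,5-dimethoxyphenyl)propan-2-yl]carbamate, via aryl Grignard reagent 9 (not isolated)
Conditions: Mg, THF, reflux; then CuI (10 mol %), 8, −30 °C → 0 °C; then H2O
Reagents that add atoms: none
Why: Copper-catalysed Grignard ring opening of an N-acyl-activated aziridine (SN2 at the unsubstituted CH2), so the stereocentre of 8 is untouched and becomes C3 (S) of the target.

**Step 4**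
Reactants: 10 tert-butyl N-[(2S)-1-(3,5-dimethoxyphenyl)propan-2-yl]carbamate
Product: 12 N-[(2S)-1-(3,5-dimethoxyphenyl)propan-2-yl]acetamide, via amine hydrochloride 11 (not isolated)
Conditions: 4 M HCl in dioxane, rt; evaporate; then Ac2O, Et3N, CH2Cl2, 0 °C → rt
Reagents that add atoms: acetic anhydride, CC(=O)OC(C)=O
Why: Acidolysis of the tert-butyl carbamate (loss of isobutene and CO2) followed by N-acetylation of the liberated amine; the stereocentre is not involved.

**Step 5 (key step)**
Reactants: 6 8-methoxy-3-methylnaphthalen-1-ol; 12 N-[(2S)-1-(3,5-dimethoxyphenyl)propan-2-yl]acetamide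
Product: 14 N-[(2S)-1-[2-(4-hydroxy-5-methoxy-2-methylnaphthalen-1-yl)-3,5-dimethoxyphenyl]propan-2-yl]acetamide, via naphthyloxy-λ3-iodane 13 (not isolated)
Conditions: PhI(OAc)2 (1.05 equiv, added over 1 h), 12 (3 equiv, excess recovered), (CF3)2CHOH, −20 °C → 0 °C
Reagents that add atoms: none
Why: Proposed new method: only the naphthol can exchange onto iodine, giving 13, which in the ionising, non-nucleophilic fluoroalcohol acts as a naphthoxenium (vinylogous enolonium) electrophile; its C4 (para to oxygen, less shielded than C2 between the O–I group and the methyl) is attacked by the most nucleophilic carbon of 12 (C2/C6, two equivalent sites ortho to the side chain and para to OMe), PhI and AcOH leave and rearomatisation gives the 4-aryl-1-naphthol; the closest known reaction type is the trivalent-iodine-mediated oxidative para cross-coupling of phenols and naphthols with methoxyarenes in fluoroalcohols; no stereocentre is formed and the hindered axis arises as both atropisomers.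

**Step 6**
Reactants: 14 N-[(2S)-1-[2-(4-hydroxy-5-methoxy-2-methylnaphthalen-1-yl)-3,5-dimethoxyphenyl]propan-2-yl]acetamide
Product: 15 N-[(2S)-1-[2-(4,5-dimethoxy-2-methylnaphthalen-1-yl)-3,5-dimethoxyphenyl]propan-2-yl]acetamide
Conditions: MeI, K2CO3, acetone, reflux
Reagents that add atoms: iodomethane, CI
Why: Williamson etherification: K2CO3 deprotonates the naphthol but not the secondary acetamide, so MeI alkylates oxygen only; the stereocentre is not involved.

**Step 7**
Reactants: 15 N-[(2S)-1-[2-(4,5-dimethoxy-2-methylnaphthalen-1-yl)-3,5-dimethoxyphenyl]propan-2-yl]acetamide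
Product: 16 (3S)-5-(4,5-dimethoxy-2-methylnaphthalen-1-yl)-6,8-dimethoxy-1,3-dimethyl-3,4-dihydroisoquinoline
Conditions: POCl3, MeCN, reflux; then aq. NaOH
Reagents that add atoms: none
Why: Bischler–Napieralski cyclodehydration: the POCl3-activated amide carbon attacks the one free ring position ortho to the side chain, which is para and ortho to the two methoxy groups, closing the nitrogen ring; C3 is untouched.

**Step 8**
Reactants: 16 (3S)-5-(4,5-dimethoxy-2-methylnaphthalen-1-yl)-6,8-dimethoxy-1,3-dimethyl-3,4-dihydroisoquinoline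
Product: 17 (1S,3S)-5-(4,5-dimethoxy-2-methylnaphthalen-1-yl)-6,8-dimethoxy-1,3-dimethyl-1,2,3,4-tetrahydroisoquinoline
Conditions: LiAlH4, AlMe3, THF, −78 °C → −20 °C; then H2O
Reagents that add atoms: none
Why: Substrate-controlled imine reduction: AlMe3 binds the imine nitrogen and pushes the C3 methyl pseudo-axial (A(1,2) strain), so axial hydride delivery from LiAlH4 gives the 1,3-trans product, i.e. (1S) from (3S).

**Compound list**
1 | N,N-diethyl-2-methoxybenzamide | CCN(CC)C(=O)c1ccccc1OC | starting material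
2 | 3-bromo-2-methylprop-1-ene (methallyl bromide) | C=C(C)CBr | starting material
3 | [2-(diethylcarbamoyl)-3-methoxyphenyl]lithium | CCN(CC)C(=O)c1c([Li])cccc1OC | intermediate
4 | [2-(diethylcarbamoyl)-3-methoxyphenyl]magnesium bromide | CCN(CC)C(=O)c1c([Mg]Br)cccc1OC | intermediate
5 | N,N-diethyl-2-methoxy-6-(2-methylprop-2-en-1-yl)benzamide | CCN(CC)C(=O)c1c(CC(C)=C)cccc1OC | intermediate
6 | 8-methoxy-3-methylnaphthalen-1-ol | COc1cccc2cc(C)cc(O)c12 | intermediate
7 | 1-bromo-3,5-dimethoxybenzene | COc1cc(Br)cc(OC)c1 | starting material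
8 | tert-butyl (2S)-2-methylaziridine-1-carboxylate | C[C@H]1CN1C(=O)OC(C)(C)C | starting material
9 | (3,5-dimethoxyphenyl)magnesium bromide | COc1cc([Mg]Br)cc(OC)c1 | intermediate
10 | tert-butyl N-[(2S)-1-(3,5-dimethoxyphenyl)propan-2-yl]carbamate | COc1cc(C[C@H](C)NC(=O)OC(C)(C)C)cc(OC)c1 | intermediate
11 | (2S)-1-(3,5-dimethoxyphenyl)propan-2-aminium chloride | COc1cc(C[C@H](C)[NH3+])cc(OC)c1.[Cl-] | intermediate
12 | N-[(2S)-1-(3,5-dimethoxyphenyl)propan-2-yl]acetamide | COc1cc(C[C@H](C)NC(C)=O)cc(OC)c1 | intermediate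
13 | (acetyloxy)[(8-methoxy-3-methylnaphthalen-1-yl)oxy](phenyl)-λ3-iodane | COc1cccc2cc(C)cc(OI(OC(C)=O)c3ccccc3)c12 | intermediate
14 | N-[(2S)-1-[2-(4-hydroxy-5-methoxy-2-methylnaphthalen-1-yl)-3,5-dimethoxyphenyl]propan-2-yl]acetamide | COc1cc(OC)c(-c2c(C)cc(O)c3c(OC)cccc23)c(C[C@H](C)NC(C)=O)c1 | intermediate
15 | N-[(2S)-1-[2-(4,5-dimethoxy-2-methylnaphthalen-1-yl)-3,5-dimethoxyphenyl]propan-2-yl]acetamide | COc1cc(OC)c(-c2c(C)cc(OC)c3c(OC)cccc23)c(C[C@H](C)NC(C)=O)c1 | intermediate
16 | (3S)-5-(4,5-dimethoxy-2-methylnaphthalen-1-yl)-6,8-dimethoxy-1,3-dimethyl-3,4-dihydroisoquinoline | COc1cc(OC)c2c(c1-c1c(C)cc(OC)c3c(OC)cccc13)C[C@H](C)N=C2C | intermediate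
17 | (1S,3S)-5-(4,5-dimethoxy-2-methylnaphthalen-1-yl)-6,8-dimethoxy-1,3-dimethyl-1,2,3,4-tetrahydroisoquinoline | COc1cc(OC)c2c(c1-c1c(C)cc(OC)c3c(OC)cccc13)C[C@H](C)N[C@H]2C | target

**Totals**
Total step count: 8.
Longest linear sequence: 6 steps (1 → 5 → 6 → 14 → 15 → 16 → 17, or equally 7 → 10 → 12 → 14 → 15 → 16 → 17).

**Three steps most likely to fail**

Step 5 (oxidative naphthol–arene coupling). The risks are homocoupling of 6, over-oxidation of the product naphthol 14, attack at C2 of the naphthol or at the carbon between the two methoxy groups of 12, and the steric demand of a tetra-ortho-substituted axis. The fallback sets out from 6 and 12 and comes back at 15. N-Bromosuccinimide (MeCN, 0 °C) brominates 6 para to the hydroxyl to give 4-bromo-8-methoxy-3-methylnaphthalen-1-ol F1. MeI/K2CO3 in acetone then gives 1-bromo-4,5-dimethoxy-2-methylnaphthalene F2. Bromine–lithium exchange with n-BuLi (THF, −78 °C) gives (4,5-dimethoxy-2-methylnaphthalen-1-yl)lithium F3, which is trapped with B(OMe)3 and hydrolysed with aq. HCl to (4,5-dimethoxy-2-methylnaphthalen-1-yl)boronic acid F4. Separately, 12 is iodinated ortho to the side chain (N-iodosuccinimide, cat. CF3CO2H, MeCN) to give N-[(2S)-1-(2-iodo-3,5-dimethoxyphenyl)propan-2-yl]acetamide F5. Suzuki–Miyaura coupling of F4 with F5 (Pd(OAc)2, SPhos, K3PO4, toluene/H2O, 100 °C) gives 15 directly.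

Step 8 (trans-selective reduction). The risk is an insufficient trans:cis ratio at C1, since simple hydride or hydrogenation conditions favour the cis isomer. The fallback sets out from 16 and comes back at 17. Benzyl bromide (MeCN, 60 °C) quaternises the imine nitrogen to give (3S)-2-benzyl-5-(4,5-dimethoxy-2-methylnaphthalen-1-yl)-6,8-dimethoxy-1,3-dimethyl-3,4-dihydroisoquinolin-2-ium bromide F6. The N-benzyl group forces the C3 methyl axial, so NaBH4 (MeOH, −78 °C → 0 °C) delivers hydride axially to give (1S,3S)-2-benzyl-5-(4,5-dimethoxy-2-methylnaphthalen-1-yl)-6,8-dimethoxy-1,3-dimethyl-1,2,3,4-tetrahydroisoquinoline F7. Hydrogenolysis (H2, Pd on carbon, MeOH) removes the benzyl group and gives 17.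

Step 3 (aziridine opening). The risks are Grignard attack at the carbamate carbonyl and halide opening of the aziridine by magnesium salts. The fallback sets out from 7 (through the same Grignard reagent 9) and comes back at 12. Reagent 9 opens (R)-2-methyloxirane (CuI cat., THF, −30 °C → 0 °C) at the CH2 to give (2R)-1-(3,5-dimethoxyphenyl)propan-2-ol F8. Mitsunobu azidation (PPh3, diisopropyl azodicarboxylate, diphenylphosphoryl azide, THF, 0 °C → rt) proceeds with inversion to give 1-[(2S)-2-azidopropyl]-3,5-dimethoxybenzene F9. Hydrogenation (H2, Pd on carbon, EtOAc) in the presence of Ac2O reduces the azide to (2S)-1-(3,5-dimethoxyphenyl)propan-2-amine F10, which is acetylated in the same flask to 12.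

**Further compounds**
F1 | step 5 | 4-bromo-8-methoxy-3-methylnaphthalen-1-ol | COc1cccc2c(Br)c(C)cc(O)c12
F2 | step 5 | 1-bromo-4,5-dimethoxy-2-methylnaphthalene | COc1cccc2c(Br)c(C)cc(OC)c12
F3 | step 5 | (4,5-dimethoxy-2-methylnaphthalen-1-yl)lithium | COc1cccc2c([Li])c(C)cc(OC)c12
F4 | step 5 | (4,5-dimethoxy-2-methylnaphthalen-1-yl)boronic acid | COc1cccc2c(B(O)O)c(C)cc(OC)c12
F5 | step 5 | N-[(2S)-1-(2-iodo-3,5-dimethoxyphenyl)propan-2-yl]acetamide | COc1cc(OC)c(I)c(C[C@H](C)NC(C)=O)c1
F6 | step 8 | (3S)-2-benzyl-5-(4,5-dimethoxy-2-methylnaphthalen-1-yl)-6,8-dimethoxy-1,3-dimethyl-3,4-dihydroisoquinolin-2-ium bromide | COc1cc(OC)c2c(c1-c1c(C)cc(OC)c3c(OC)cccc13)C[C@H](C)[N+](Cc1ccccc1)=C2C.[Br-]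
F7 | step 8 | (1S,3S)-2-benzyl-5-(4,5-dimethoxy-2-methylnaphthalen-1-yl)-6,8-dimethoxy-1,3-dimethyl-1,2,3,4-tetrahydroisoquinoline | COc1cc(OC)c2c(c1-c1c(C)cc(OC)c3c(OC)cccc13)C[C@H](C)N(Cc1ccccc1)[C@H]2C
F8 | step 3 | (2R)-1-(3,5-dimethoxyphenyl)propan-2-ol | COc1cc(C[C@@H](C)O)cc(OC)c1
F9 | step 3 | 1-[(2S)-2-azidopropyl]-3,5-dimethoxybenzene | COc1cc(C[C@H](C)N=[N+]=[N-])cc(OC)c1
F10 | step 3 | (2S)-1-(3,5-dimethoxyphenyl)propan-2-amine | COc1cc(C[C@H](C)N)cc(OC)c1
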